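All constants are made up; the rest is arithmetic.

How much of the substrate has become target and crystals together after 8.0 d, and which change adds the most?

    2 substrate → homo dimer (k1 = 0.80 M⁻¹ h⁻¹)
    substrate → side product (k2 = 0.0050 h⁻¹)
    gas phase ⇌ dissolved gas, rate k3*(csat - [dissolved gas]) (k3 = 1.4 h⁻¹, csat = 1.2 mM)
    crystals ⇌ target, rate k4*(cs4 - [target]) while solid is left; crystals form when [target] > cs4 (cs4 = 0.39 mM, k4 = 1.7 h⁻¹)
    substrate + dissolved gas ⇌ target (K5 = 27000 M⁻¹, k5 = 20 M⁻¹ h⁻¹)

substrate 0.020 M; gas phase 1.2 mM (held); time 8.0 d

- a species is counted by the substrate in it: one homo dimer counts as two
- amounts and yields of target count crystals too
- two of one species on the left: rate k times its square, two consumed each time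
- given per volume of solution although it is solid: crystals
- at the start none of the gas is dissolved
- run time (flask): 8.0 d

- how much target and crystals together there is at 8.0 d, in percent of the substrate charged
- the change that raises the amount of target and crystals together at 8.0 d, in percent of the substrate charged most ("none" if none brings more than 2 percentage points) (east / north-east / west / south-east / none)
- amount of target and crystals together at 8.0 d, in percent of the substrate charged, after south-east

- east: doubling the solubility in step 4, all else as stated
- north-east: doubling the dissolution coefficient of step 4, all else as stated
- west: doubling the saturation concentration of gas phase, all else as stated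
- south-east: doubling the transfer coefficient of step 3, all else as stated

Follow the substrate left, not the product made. Let a be the rate constant of the target step times c(dissolved gas), a pseudo-first-order constant, which is 0.0240 h⁻¹ with the gas at saturation. Let b be the side-product constant, 0.0050 h⁻¹. The dimer step removes substrate at 2·0.80 M⁻¹ h⁻¹·c(substrate) per unit of substrate, and this term fades as c(substrate) falls. At each moment, then, the target takes the share a/(a + b + 2·0.80 M⁻¹ h⁻¹·c(substrate)).

With a held steady, adding these shares from the charge down to zero gives the yield a/(a + b) × ln(1 + D)/D. Here D, the dimer number, is the dimer loss at the charge over the first-order losses: 0.0290 h⁻¹ goes into it, so D is 1.10.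

You may drop the way back: with c(target) at the solubility 0.39 mM and the gas at saturation, the equilibrium of the target step holds hardly any of the charge as substrate. You may also run to zero, since the first-order losses by themselves leave 0.382% by the end.

Saturated gas gives 55.8%. But the transfer, with a time of 0.714 h, is quicker than the substrate's 16.4 h at the charge, so once the gas has risen from none it stands near where delivery equals uptake at the charge, at 0.933 mM. Held through the run, that level gives 49.9%. I commit to a yield between these two figures.

Doubling the saturation concentration gives 70.9% at saturated gas. Doubling the transfer coefficient leaves the upper figure and lifts the lower to 52.7%. The crystal constants do not enter the formula.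

The forecast gave 52.3% (range 50% to 55%), west as the best change, and 54% after south-east (range 51.5% to 56.5%), holding that “doubling the saturation concentration roughly doubles the target rate and clearly wins”.

The simulation gives 51.6%, above 49.9% and below 55.8%. The best change is west, with a gain of 15 percentage points, against 15 points between the two saturated-gas figures of the formula. South-east gives 53.4%, a gain of 1.8 points, while east moves the yield by −0.11 points and north-east by 0 points. The neighbour flask, charged with 0.0080 M, has a D of 0.441, which gives 68.6% at saturated gas and 66.2% at the starting gas level. That neighbour flask gives 66.2%, with homo dimer at 18.4% against 35.8% in the first flask.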